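A flask cannot hold more open intermediate than its substrate has so far opened. So take the case without any drain as the zero of your scale. Every opened molecule stays, and the curve is the opening curve itself, which I call the ceiling. What falls short of it has gone on, for instance with second intermediate to target.

common to all: gas 61 mM (held)
- ash: substrate 0.74 M; capture agent 0.022 M; temperature 0 °C; run made earlier
- elm: substrate 1.7 M; capture agent 0.022 M; temperature 25 °C; run made earlier
- south: substrate 1.1 M; capture agent 0.0220 M; temperature 5 °C; time 12 min
- south-east: substrate 1.1 M; capture agent 0.0220 M; temperature 45 °C; time 12 min
- north-west: substrate 1.1 M; capture agent 0.0220 M; at 5 °C until 4.0 min, from then on at 45 °C; time 12 min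
- east: substrate 1.1 M; capture agent 0.0220 M; temperature 25 °C; time 12 min

- ash (time / min: open intermediate / %, target / %): 1.00: 3, 1; 1.50: 2, 0; 2.50: 5, 0; 4.00: 7, 3; 8.00: 11, 0; 12.0: 18, 0
- elm (time / min: open intermediate / %, target / %): 0.333: 6, 0; 0.500: 14, 2; 1.00: 25, 0; 1.33: 28, 2; 3.00: 49, 6; 4.00: 54, 6

(standard deviation of a reading: 1.5 percentage points)

1. the best flask by amount of open intermediate, in percent of the substrate charged; "all alike" if 1.5 percentage points covers them all (south / south-east / north-west / east / all alike)
2. amount of open intermediate at the end, in percent of the substrate charged, south
3. amount of open intermediate at the end, in percent of the substrate charged, south-east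
4. amount of open intermediate at the end, in percent of the substrate charged, north-west
5. amount of open intermediate at the end, in percent of the substrate charged, east

- at the start none of partner is dissolved
- what was read earlier has a scatter of 1.5 percentage points, one standard deviation
- candidate steps: open intermediate + capture agent -> trapped intermediate; substrate -> open intermediate; 2 second intermediate -> homo product; partner -> second intermediate; gas <-> partner; open intermediate + second intermediate -> target; partner + target -> over-reaction product

Read the opening from the runs, assuming first order, so that percentages ignore the charge. In ash, open intermediate reads 18% after 12.0 min with target at 0%, which gives a constant of 0.0165 min⁻¹. In elm, open intermediate and target together read 55.0% after 3.00 min, which gives 0.266 min⁻¹. These two readings give an activation energy of 75.3 kJ mol⁻¹.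

Now draw the ceilings. The ceiling of south starts with a slope of 0.0300 min⁻¹. Its half-life is longer than the run, so this ceiling shows no knee and ends at 30.2%. The ceiling of east bends at 2.61 min and reaches 95.9%. The ceiling of south-east starts at 1.79 min⁻¹, so its opening half-life, 0.386 min, puts the knee almost at the start and the level at >99.9%. The ceiling of north-west creeps to 11.3% by 4.0 min, then bends just as sharply.

Elm shows target at 6% after 4.00 min, so the drain is real. South-east spends nearly all of its run past the knee, exposed to that drain. My own expectation is south just under its ceiling, south-east and north-west far under theirs, and east on top.

The forecast, holding that "this drain is strongly activated", said east, with 30% in south, 10% in south-east, 28% in north-west and 68% in east.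

The flasks give 26.7% in south, 15.7% in south-east, 34.6% in north-west and 51.8% in east, so east leads.

    open intermediate + capture agent → trapped intermediate (k = 0.00200 M⁻¹ s⁻¹, Ea = 52.0 kJ mol⁻¹)
    substrate → open intermediate (k = 0.00440 s⁻¹, Ea = 76.0 kJ mol⁻¹)
    2 second intermediate → homo product (k = 0.0210 M⁻¹ s⁻¹, Ea = 60.0 kJ mol⁻¹)
    partner → second intermediate (k = 0.0270 s⁻¹, Ea = 84.0 kJ mol⁻¹)
    gas ⇌ partner, rate k5*(csat - [partner]) (kL = 0.0490 s⁻¹)
    open intermediate + second intermediate → target (k = 0.0220 M⁻¹ s⁻¹, Ea = 48.0 kJ mol⁻¹)
    partner + target → over-reaction product (k = 0.280 M⁻¹ s⁻¹, Ea = 46.0 kJ mol⁻¹)
    (constants at 25 °C)

In south-east, half of the opening is done by 0.382 min, where the half-life put it at 0.386 min, far shorter than the run of 12 min. Later steps carry on from there: at 6.05 min, open intermediate in south-east goes 95 times as fast into target as into trapped intermediate.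

Read south-east itself at 5.0 min. That time is 13.0 half-lives, so the reckoning leaves 0.0126% of the substrate. That flask holds 0.012% substrate and 57.3% open intermediate, which is 43 percentage points under the ceiling.

The earlier runs and the new flask are simulated from invented constants; the scatter is artificial.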